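# The target by thermal ring C annulation of 3,5-dimethoxyphenol

## The problem

The target is a flavonol: a benzopyran-4-one (rings A and C) carrying ring B on C2, with five oxygen substituents and no stereocentre. The difficulty is therefore one of regiochemistry and of timing, not of configuration. The enolic O3 on ring C and the phenolic O3' on ring B carry sulfate half-esters, while O4' and O5 must end as free hydroxyls and O7 as a methyl ether. O3' and O4' are neighbours on ring B and can only be told apart reliably while ring B is still a simple catechol. Sulfate half-esters are lost in acid and cannot be carried through a synthesis, but they tolerate base. They must therefore go on next to last, and whatever is removed after them has to leave under basic or neutral conditions. The 5-hydroxyl is hydrogen-bonded to the C4 carbonyl, so it needs no protection during sulfation; conversely, a 5-O-methyl group is the one methyl ether that a Lewis acid removes selectively by chelation. The feature that allows a short construction is the phloroglucinol pattern of ring A. In 3,5-dimethoxyphenol the two carbons ortho to the hydroxyl are equivalent and activated by three oxygens, so the future C4a is a strong carbon nucleophile beside the future O1. C4, the oxygenated C3 and the aryl-bearing C2 then map onto an α-alkoxy aroylacetate. Joining these two pieces needs about 240 °C in a phenolic melt, so the protecting groups must be chosen for heat first and for orthogonality second.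

## Retrosynthesis

**Last deprotection.** Target 14 is traced to the disodium disulfate 13 by cutting the sulfonyl S–O bond at O4'. A benzyl ether removed by hydrogenolysis was the neighbouring choice. An arenesulfonate is preferred because it survives 240 °C and BCl3, and because it is released by hydroxide, the one reagent class that sulfate monoester anions ignore. The forward step must cleave an activated aryl sulfonate without opening ring C.

**Sulfation.** 13 is traced to triol 12 by cutting the O3–S and O3'–S bonds. In 12 only the two hydroxyls that are to be sulfated are reactive: O4' is blocked and the chelated 5-OH is the least reactive hydroxyl of a flavonol. Nothing but an SO3–amine complex is needed.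

**Global ether cleavage.** 12 is traced to flavone 11 by cutting two O–benzyl bonds (O3, O3') and the O5–methyl bond. Acid-labile ethers on O3 and O3' would have needed two separate removal steps and would not be safe in the hot melt of the annulation. Benzyl ethers are heat-proof, and BCl3 removes them together with the chelated 5-O-methyl group in one operation. The forward step must leave the 7-O-methyl ether and the sulfonate untouched.

**Ring C.** 11 is traced to keto ester 7 and 3,5-dimethoxyphenol 8 by cutting C4–C4a and O1–C2, through the aroylketene 9 and the diketone 10. The neighbouring cuts are O1–C2 with C2–C3 (acyl shift on a preformed 2-hydroxyaryl ketone) or C2–C1' (cross-coupling). Both need a ring A ketone that must first be made. The chosen cut uses a purchased, symmetric phenol and takes the tricyclic flavone back to a monocyclic phenol and an acyclic keto ester. The forward reaction must acylate the ortho carbon rather than stop at oxygen, give the chromone and not the coumarin, and spare every protecting group at 240 °C.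

**Keto ester.** 7 is traced through the aldol 6 to aldehyde 3 and ethyl 2-(benzyloxy)acetate 4 (enolate 5) by cutting the bond between the future C2 and C3. A Claisen acylation with a benzoic acid derivative was the alternative. It needs a saponification that the sulfonate would not survive and an excess of enolate. Aldol addition followed by oxidation uses one equivalent of each partner, and the stereocentres it creates are of no consequence.

**Ring B.** 3 is traced through the monosulfonate 2 to 3,4-dihydroxybenzaldehyde 1 by cutting the O–benzyl and O–sulfonyl bonds. The 4-OH, para to the formyl group, is the more acidic phenol and reacts first with one equivalent of base. This places the sulfonate on the oxygen that becomes O4' and leaves the future O3' for the benzyl group.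

## Roads not taken

**Alternative 1:** The same C4–C4a bond is cut, but C4 is taken back to the terminal carbon of an alkyne instead of an ester carbonyl. In the forward direction the propargylic aryl ether A1 would be treated with Ph3PAuNTf2 (monovalent gold) and a quinoline N-oxide. Oxygen transfer to the gold-bound alkyne gives an α-oxo gold carbene on the terminal carbon, which attacks the ortho carbon of the dimethoxyphenyl ether and closes ring C as the chroman-3-one A2.
- Merits: the closure runs near room temperature, is catalytic, and tolerates acetal protecting groups that a thermal route must exclude. The symmetry of ring A again removes any regiochemical question.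
- Weak points: A2 has a methylene at C4 and a ketone at C3. The C4 carbonyl and the C2–C3 double bond would have to be added afterwards by benzylic oxidation and dehydrogenation of an enolisable, air-sensitive 2-arylchroman-3-one. A1 is a benzylic and propargylic aryl ether that is awkward to make and prone to ionise under the Lewis-acidic catalyst.
- Comparison: in mildness the gold route is better. The chosen plan sets against this a ring C that arrives with C3 and C4 at the final oxidation state, purchased components, and several fewer operations.

**Alternative 2:** Ring A is cut across four bonds and built onto a finished pyranone. Irradiation of the pyranonyl diazoketone A3 would trigger a Wolff rearrangement to a vinylketene (C8–C8a). Cycloaddition with methoxyethyne A4 (C5–C6 and C7–C8), four-electron ring opening and six-electron closure (C4a–C5) would then give phenol A5.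
- Merits: ring A emerges with exactly the pattern of the target, a free 5-hydroxyl and the 7-methoxy group placed by the polarity of the alkyne. No demethylation is needed. In this respect it is better than the chosen plan.
- Weak points: A3 is a fully substituted 4-pyranone whose preparation would be longer than the whole chosen route. 4-Pyranones are photoactive and can isomerise under the light needed for the Wolff step. A4 is volatile and unstable. A benzene ring that can be bought is being built.
- Comparison: the chosen plan must cleave a 5-O-methyl group, but this happens in the same BCl3 operation that removes the benzyl ethers, so it costs no step.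

**Alternative 3:** C1'–C2, C2–C3 and O1–C2 are cut, and carbon monoxide becomes C2. With Pd(OAc)2, 1,4-bis(diphenylphosphino)butane, DBU and CO, bromide A6 would add to zerovalent palladium formed in the flask and insert CO. The aroylpalladium species would acylate the phenol of hydroxyketone A7, and base would then move the aroyl group to the ketone α-carbon and close ring C to flavone A8.
- Merits: three components join in one flask at about 100–120 °C. Acid-labile groups are tolerated, and O5 and O7 are differentiated from the start, so no selective demethylation is needed. In mildness and in ring A differentiation it is equal or better.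
- Weak points: A7 must be prepared in several steps from a desymmetrised phloroglucinol. Its α-alkoxy ketone is flanked by two ortho substituents, which hinders the acyl shift. The electron-rich bromide A6 is slow in oxidative addition, and the step needs CO under pressure.
- Comparison: the chosen plan sets against this a ring A and a C3 unit that are both purchased, an eight-step linear route, and no gas handling.

Key step: step 5

## Route

Assumption: the target is taken as the free bis(hydrogen sulfate) that its structure shows; the sodium salt is the form that keeps, so the acid is released only in the last work-up.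

Step 1
Reactants: 1 3,4-dihydroxybenzaldehyde
Product: 2 4-formyl-2-hydroxyphenyl 4-methylbenzenesulfonate
Conditions: TsCl (1.0 equiv), K2CO3 (1.0 equiv), acetone, 0 °C to 20 °C
Reagents that add atoms: 4-methylbenzenesulfonyl chloride, Cc1ccc(S(Cl)(=O)=O)cc1
Why: Regioselective O-sulfonylation of a catechol; with one equivalent of weak base only the more acidic 4-OH, para to the formyl group, is ionised, the same bias that governs the well-known 4-O-alkylation of this aldehyde.

Step 2
Reactants: 2 4-formyl-2-hydroxyphenyl 4-methylbenzenesulfonate
Product: 3 2-(benzyloxy)-4-formylphenyl 4-methylbenzenesulfonate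
Conditions: BnBr (1.2 equiv), K2CO3, DMF, 20 °C
Reagents that add atoms: benzyl bromide, BrCc1ccccc1
Why: Williamson etherification of the remaining phenol; the aryl sulfonate is inert to carbonate at room temperature and a shift of the sulfonyl group between neighbouring oxygens is geometrically disfavoured.

Step 3
Reactants: 4 ethyl 2-(benzyloxy)acetate; 3 2-(benzyloxy)-4-formylphenyl 4-methylbenzenesulfonate
Product: 6 ethyl 2-(benzyloxy)-3-{3-(benzyloxy)-4-[(4-methylphenyl)sulfonyloxy]phenyl}-3-hydroxypropanoate (racemic syn/anti mixture), via lithium ester enolate 5 (not isolated)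
Conditions: LiN(iPr)2 (1.1 equiv), THF, −78 °C; then 3, −78 °C; AcOH quench
Reagents that add atoms: none
Why: Aldol addition of a lithium ester enolate to a non-enolisable aromatic aldehyde, much faster at −78 °C than attack on the sulfonate. Both new stereocentres form without control, which is of no consequence because one is oxidised in step 4 and the other becomes sp2 in step 5.

Step 4
Reactants: 6 ethyl 2-(benzyloxy)-3-{3-(benzyloxy)-4-[(4-methylphenyl)sulfonyloxy]phenyl}-3-hydroxypropanoate
Product: 7 ethyl 2-(benzyloxy)-3-{3-(benzyloxy)-4-[(4-methylphenyl)sulfonyloxy]phenyl}-3-oxopropanoate (racemic)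
Conditions: Dess–Martin periodinane, CH2Cl2, 0 °C to 20 °C
Reagents that add atoms: none
Why: Dess–Martin oxidation of a benzylic secondary alcohol under neutral conditions, which avoids base-induced retro-Claisen cleavage of the β-keto ester; both diastereomers of 6 converge on one racemic product.

Step 5
Reactants: 7 ethyl 2-(benzyloxy)-3-{3-(benzyloxy)-4-[(4-methylphenyl)sulfonyloxy]phenyl}-3-oxopropanoate; 8 3,5-dimethoxyphenol
Product: 11 2-(benzyloxy)-4-[3-(benzyloxy)-5,7-dimethoxy-4-oxo-4H-chromen-2-yl]phenyl 4-methylbenzenesulfonate, via aroylketene 9 (not isolated), via hydroxyaryl diketone 10 (not isolated)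
Conditions: 8 (3 equiv), neat melt (or Ph2O), 240 °C, N2 sweep, 30 min
Reagents that add atoms: none
Why: This is the Mentzer thermal pyrone condensation, the acid-free relative of the Simonis chromone synthesis, applied to an α-alkoxy aroylacetate. At 240 °C keto ester 7 loses ethanol to give aroylketene 9. The ketene is captured by phenol 8 reversibly at oxygen and irreversibly at the ortho carbon, where the phenolic O–H is delivered to the acyl oxygen of the ketene in a six-centre transition state; this forms C4–C4a and gives diketone 10. The phenol oxygen of 10 then adds to the aroyl carbonyl in a 6-exo-trig closure and the hemiketal loses water, which forms O1–C2 and ring C. No stereocentre is created, and the one in 7 is erased as C3 becomes sp2. The chromone is expected instead of the coumarin because no acid is present, so the ring carbon meets the ketene carbon and not the ketone. A single regioisomer should follow from the equivalence of the two ortho carbons of 8, while the para carbon, flanked by two methoxy groups and out of reach of the O–H delivery, is not expected to compete. Benzyl ethers and the aryl sulfonate contain no bond that is labile to heat or to a weakly acidic phenol, which is why they were chosen for this step.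

Step 6
Reactants: 11 2-(benzyloxy)-4-[3-(benzyloxy)-5,7-dimethoxy-4-oxo-4H-chromen-2-yl]phenyl 4-methylbenzenesulfonate
Product: 12 4-(3,5-dihydroxy-7-methoxy-4-oxo-4H-chromen-2-yl)-2-hydroxyphenyl 4-methylbenzenesulfonate
Conditions: BCl3 (6 equiv), pentamethylbenzene (6 equiv), CH2Cl2, −78 °C to 0 °C; aqueous work-up
Reagents that add atoms: none
Why: Lewis-acid ether cleavage: BCl3 removes both benzyl ethers, with pentamethylbenzene trapping the benzyl cations, and cleaves the 5-O-methyl group through the boron chelate that bridges it to the C4 carbonyl. The unchelated 7-O-methyl ether and the aryl sulfonate are inert under these conditions.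

Step 7
Reactants: 12 4-(3,5-dihydroxy-7-methoxy-4-oxo-4H-chromen-2-yl)-2-hydroxyphenyl 4-methylbenzenesulfonate
Product: 13 disodium 5-hydroxy-7-methoxy-2-{4-[(4-methylphenyl)sulfonyloxy]-3-(sulfonatooxy)phenyl}-4-oxo-4H-chromen-3-yl sulfate
Conditions: SO3·pyridine (8 equiv), pyridine, 25–40 °C; then NaHCO3 (aq.) to pH 8; C18 or Sephadex LH-20
Reagents that add atoms: sulfur trioxide–pyridine complex, O=S(=O)=O.c1ccncc1; sodium hydrogen carbonate, [Na+].OC(=O)[O-]
Why: O-Sulfation with an SO3–amine complex; O3 and O3' are the only reactive hydroxyls, because O4' is blocked and the 5-OH, hydrogen-bonded to the carbonyl, is the least reactive hydroxyl of a flavonol. The product is kept as the sodium salt, in which the half-esters are stable.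

Step 8
Reactants: 13 disodium 5-hydroxy-7-methoxy-2-{4-[(4-methylphenyl)sulfonyloxy]-3-(sulfonatooxy)phenyl}-4-oxo-4H-chromen-3-yl sulfate
Product: 14 5-hydroxy-2-[4-hydroxy-3-(sulfooxy)phenyl]-7-methoxy-4-oxo-4H-chromen-3-yl hydrogen sulfate
Conditions: NaOH (1 M aq., 5 equiv), 25–40 °C, N2; then HCl (aq.) to pH 2, 0 °C; C18 desalting
Reagents that add atoms: none
Why: Hydrolytic S–O cleavage of an activated aryl arenesulfonate: the 4'-phenoxide, conjugated through C2 with the ring C carbonyl, is a good leaving group, while sulfate monoester anions are not attacked by hydroxide. Cold acidification then releases the acid form.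

## Compound list

1 | 3,4-dihydroxybenzaldehyde | O=Cc1ccc(O)c(O)c1 | starting material
2 | 4-formyl-2-hydroxyphenyl 4-methylbenzenesulfonate | Cc1ccc(cc1)S(=O)(=O)Oc1ccc(C=O)cc1O | intermediate
3 | 2-(benzyloxy)-4-formylphenyl 4-methylbenzenesulfonate | Cc1ccc(cc1)S(=O)(=O)Oc1ccc(C=O)cc1OCc1ccccc1 | intermediate
4 | ethyl 2-(benzyloxy)acetate | CCOC(=O)COCc1ccccc1 | starting material
5 | lithium 2-(benzyloxy)-1-ethoxyethen-1-olate (enolate of 4, double-bond geometry not defined) | [Li+].CCOC([O-])=COCc1ccccc1 | intermediate (not isolated)
6 | ethyl 2-(benzyloxy)-3-{3-(benzyloxy)-4-[(4-methylphenyl)sulfonyloxy]phenyl}-3-hydroxypropanoate (syn/anti mixture, each racemic) | CCOC(=O)C(OCc1ccccc1)C(O)c1ccc(OS(=O)(=O)c2ccc(C)cc2)c(OCc2ccccc2)c1 | intermediate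
7 | ethyl 2-(benzyloxy)-3-{3-(benzyloxy)-4-[(4-methylphenyl)sulfonyloxy]phenyl}-3-oxopropanoate (racemic) | CCOC(=O)C(OCc1ccccc1)C(=O)c1ccc(OS(=O)(=O)c2ccc(C)cc2)c(OCc2ccccc2)c1 | intermediate
8 | 3,5-dimethoxyphenol | COc1cc(O)cc(OC)c1 | starting material
9 | 2-(benzyloxy)-3-{3-(benzyloxy)-4-[(4-methylphenyl)sulfonyloxy]phenyl}prop-1-ene-1,3-dione (aroylketene) | O=C=C(OCc1ccccc1)C(=O)c1ccc(OS(=O)(=O)c2ccc(C)cc2)c(OCc2ccccc2)c1 | intermediate (not isolated)
10 | 2-(benzyloxy)-1-{3-(benzyloxy)-4-[(4-methylphenyl)sulfonyloxy]phenyl}-3-(2-hydroxy-4,6-dimethoxyphenyl)propane-1,3-dione (racemic) | COc1cc(O)c(C(=O)C(OCc2ccccc2)C(=O)c2ccc(OS(=O)(=O)c3ccc(C)cc3)c(OCc3ccccc3)c2)c(OC)c1 | intermediate (not isolated)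
11 | 2-(benzyloxy)-4-[3-(benzyloxy)-5,7-dimethoxy-4-oxo-4H-chromen-2-yl]phenyl 4-methylbenzenesulfonate | COc1cc(OC)c2c(=O)c(OCc3ccccc3)c(-c3ccc(OS(=O)(=O)c4ccc(C)cc4)c(OCc4ccccc4)c3)oc2c1 | intermediate
12 | 4-(3,5-dihydroxy-7-methoxy-4-oxo-4H-chromen-2-yl)-2-hydroxyphenyl 4-methylbenzenesulfonate | COc1cc(O)c2c(=O)c(O)c(-c3ccc(OS(=O)(=O)c4ccc(C)cc4)c(O)c3)oc2c1 | intermediate
13 | disodium 5-hydroxy-7-methoxy-2-{4-[(4-methylphenyl)sulfonyloxy]-3-(sulfonatooxy)phenyl}-4-oxo-4H-chromen-3-yl sulfate | COc1cc(O)c2c(=O)c(OS(=O)(=O)[O-])c(-c3ccc(OS(=O)(=O)c4ccc(C)cc4)c(OS(=O)(=O)[O-])c3)oc2c1.[Na+].[Na+] | intermediate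
14 | 5-hydroxy-2-[4-hydroxy-3-(sulfooxy)phenyl]-7-methoxy-4-oxo-4H-chromen-3-yl hydrogen sulfate | COc1cc(O)c2c(=O)c(OS(=O)(=O)O)c(-c3ccc(O)c(OS(=O)(=O)O)c3)oc2c1 | target

## Step count and risks

Total: 8 steps. Longest linear sequence: 8 steps (1 to 14; 4 and 8 are purchased).

**Step 5 (key step).** The most likely failures are:
- retro-Claisen cleavage of 7 by the phenol at the aroyl ketone;
- self-condensation of the aroylketene;
- O-acylation that does not go on to the ortho carbon, or incomplete dehydration of the hemiketal;
- slow transfer of the sulfonyl group to the excess phenol at 240 °C.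

Fallback: the classical acyl-shift route, which forms C2–C3 and O1–C2 instead. It sets out from 8 and 3 and returns at 11.
- Phenol 8 is acylated at the ortho carbon with benzyloxyacetyl chloride under BF3·OEt2 (O-acylation, then boron-chelated Fries shift) to 2-(benzyloxy)-1-(2-hydroxy-4,6-dimethoxyphenyl)ethan-1-one F1.
- Aldehyde 3 is oxidised with NaClO2, NaH2PO4 and 2-methyl-2-butene to 3-(benzyloxy)-4-[(4-methylphenyl)sulfonyloxy]benzoic acid F2.
- F1 and F2 are joined with EDC·HCl and DMAP to 2-[2-(benzyloxy)acetyl]-3,5-dimethoxyphenyl 3-(benzyloxy)-4-[(4-methylphenyl)sulfonyloxy]benzoate F3.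
- LiN(SiMe3)2 in THF at −78 to 0 °C effects the Baker–Venkataraman shift to diketone 10, which is closed to 11 with catalytic TsOH in toluene.

**Step 1.** Sulfonylation may be poorly selective between the two phenols or go on to the bis-sulfonate, and sulfonyl transfer between molecules may scramble the pattern under the base of step 2.

Fallback: a detour through the established 4-O-selective alkylation. It sets out from 1 and returns at 3.
- 1 with 4-methoxybenzyl chloride, NaHCO3 and NaI in DMF gives 3-hydroxy-4-[(4-methoxybenzyl)oxy]benzaldehyde F4.
- BnBr and K2CO3 give 3-(benzyloxy)-4-[(4-methoxybenzyl)oxy]benzaldehyde F5.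
- Warm acetic acid removes the 4-methoxybenzyl ether and leaves the benzyl ether, giving 3-(benzyloxy)-4-hydroxybenzaldehyde F6.
- TsCl, Et3N and catalytic DMAP give 3.

**Step 6.** Once both benzyl ethers have gone, boron chelated between O3 and the carbonyl may slow the cleavage of the 5-O-methyl group. Forcing the reaction may then erode the 7-O-methyl ether, and benzyl cations that escape the scavenger may alkylate ring A.

Fallback: separate the two events. It sets out from 11 and returns at 12.
- MgI2·OEt2 in toluene at 60 °C demethylates O5 by chelation while O3 is still an ether, giving 2-(benzyloxy)-4-[3-(benzyloxy)-5-hydroxy-7-methoxy-4-oxo-4H-chromen-2-yl]phenyl 4-methylbenzenesulfonate F7.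
- Hydrogenolysis (H2, Pd/C, EtOAc–THF) removes the benzyl ethers and gives 12. The sulfonate and the chromone double bond are expected to survive.
- Any material that has also lost the chelated 3-O-benzyl group in the first operation converges on 12 in the second.

**Step 8.** Hydroxide may add to C2 and open ring C in competition with a slow attack at sulfur, and the half-esters may hydrolyse during acidification and concentration.

Fallback: transfer the sulfonyl group to nitrogen instead of hydrolysing it. It sets out from 13 and returns at 14.
- Pyrrolidine in DMF–water at 40–50 °C converts the activated aryl sulfonate into a sulfonamide and frees the 4'-phenol without hydroxide.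
- The neutral sulfonamide is extracted, and the aqueous phase is acidified cold and desalted as in step 8.
- No new route compound is made on this path (F0).

## Further compounds

F1 | step 5 | 2-(benzyloxy)-1-(2-hydroxy-4,6-dimethoxyphenyl)ethan-1-one | COc1cc(O)c(C(=O)COCc2ccccc2)c(OC)c1
F2 | step 5 | 3-(benzyloxy)-4-[(4-methylphenyl)sulfonyloxy]benzoic acid | Cc1ccc(cc1)S(=O)(=O)Oc1ccc(C(=O)O)cc1OCc1ccccc1
F3 | step 5 | 2-[2-(benzyloxy)acetyl]-3,5-dimethoxyphenyl 3-(benzyloxy)-4-[(4-methylphenyl)sulfonyloxy]benzoate | COc1cc(OC)c(C(=O)COCc2ccccc2)c(OC(=O)c2ccc(OS(=O)(=O)c3ccc(C)cc3)c(OCc3ccccc3)c2)c1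
F4 | step 1 | 3-hydroxy-4-[(4-methoxybenzyl)oxy]benzaldehyde | COc1ccc(COc2ccc(C=O)cc2O)cc1
F5 | step 1 | 3-(benzyloxy)-4-[(4-methoxybenzyl)oxy]benzaldehyde | COc1ccc(COc2ccc(C=O)cc2OCc2ccccc2)cc1
F6 | step 1 | 3-(benzyloxy)-4-hydroxybenzaldehyde | O=Cc1ccc(O)c(OCc2ccccc2)c1
F7 | step 6 | 2-(benzyloxy)-4-[3-(benzyloxy)-5-hydroxy-7-methoxy-4-oxo-4H-chromen-2-yl]phenyl 4-methylbenzenesulfonate | COc1cc(O)c2c(=O)c(OCc3ccccc3)c(-c3ccc(OS(=O)(=O)c4ccc(C)cc4)c(OCc4ccccc4)c3)oc2c1
F0 | step 8 | none | none
A1 | alternative 1 | rac-1-({1-[4-(benzyloxy)-3-(methoxymethoxy)phenyl]prop-2-yn-1-yl}oxy)-3,5-dimethoxybenzene | C#CC(Oc1cc(OC)cc(OC)c1)c1ccc(OCc2ccccc2)c(OCOC)c1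
A2 | alternative 1 | rac-2-[4-(benzyloxy)-3-(methoxymethoxy)phenyl]-5,7-dimethoxychroman-3-one | COc1cc(OC)c2c(c1)OC(c1ccc(OCc3ccccc3)c(OCOC)c1)C(=O)C2
A3 | alternative 2 | 2-[4-(benzyloxy)-3-(methoxymethoxy)phenyl]-6-(2-diazoacetyl)-3-(methoxymethoxy)-4H-pyran-4-one | [N-]=[N+]=CC(=O)c1cc(=O)c(OCOC)c(-c2ccc(OCc3ccccc3)c(OCOC)c2)o1
A4 | alternative 2 | methoxyethyne | COC#C
A5 | alternative 2 | 2-[4-(benzyloxy)-3-(methoxymethoxy)phenyl]-5-hydroxy-7-methoxy-3-(methoxymethoxy)-4H-chromen-4-one | COc1cc(O)c2c(=O)c(OCOC)c(-c3ccc(OCc4ccccc4)c(OCOC)c3)oc2c1
A6 | alternative 3 | 1-(benzyloxy)-4-bromo-2-(methoxymethoxy)benzene | COCOc1cc(Br)ccc1OCc1ccccc1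
A7 | alternative 3 | 1-[2-(benzyloxy)-6-hydroxy-4-methoxyphenyl]-2-(methoxymethoxy)ethan-1-one | COCOCC(=O)c1c(O)cc(OC)cc1OCc1ccccc1
A8 | alternative 3 | 5-(benzyloxy)-2-[4-(benzyloxy)-3-(methoxymethoxy)phenyl]-7-methoxy-3-(methoxymethoxy)-4H-chromen-4-one | COc1cc(OCc2ccccc2)c2c(=O)c(OCOC)c(-c3ccc(OCc4ccccc4)c(OCOC)c3)oc2c1
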